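## Analysis of the target

Numbering used throughout: chromen-4-one O1, C2–C4, C4a, C5–C8, C8a (ring A benzo, ring C pyranone); ring B C1'–C6'; chain C1''–C8''.

The target 14 is an isoflavone with hydroxyls at C7 and C4' and a ten-carbon chain at C3', ortho to the C4' hydroxyl. The chain is a (1Z)-3,7-dimethylocta-1,6-dienyl group: a Z styrenyl alkene C1''=C2'', one stereocentre at C3'' (R, allylic, methyl-bearing) and a distal trisubstituted alkene C6''=C7''. With a single stereocentre there is no relative configuration to set; it has to be brought in intact and never exposed to conditions that deprotonate or ionise the allylic position. The Z geometry is the less stable one and must be made under kinetic control. The most sensitive feature is the ortho-hydroxystyrene with a pendant trisubstituted alkene: protonation at C2'' gives an ortho-quinone-methide-type cation that C6''=C7'' and the phenol oxygen trap, so acid is excluded once the chain is attached. C2 of ring C is also open to hydroxide, and both alkenes and both phenols are oxidisable. The difficulty is therefore one of order: a 1,3,4-trisubstituted ring B, a Z alkene and an oxidisable, acid-labile chain must be combined without the chain meeting an oxidant or an acid. The strategy rests on two nucleophilic carbons: C3 of ring C is the alpha carbon of an enaminone in the ring-opened form, and C1' is para to the C4' hydroxyl. The C3–C1' bond can therefore be made by removing two electrons and two protons, after which the ortho hydroxyl of ring A closes ring C at O1–C2, while a bromine at C3' waits for the chain.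

## Retrosynthetic reasoning

**14 to 13.** The last bond cut is the acyl–oxygen bond of a pivalate at the C7 oxygen. An ester is chosen because base-mediated methanolysis removes it, whereas an acetal on either phenol would need acid at a stage when the ortho-hydroxystyrene and C6''=C7'' are both present. The forward step must cleave the ester without opening ring C and without touching the Z alkene.

**13 to 7 and 12.** The C3'–C1'' bond is cut, an sp2–sp2 bond between ring B and the alkenyl carbon. A cross-coupling here transfers the chain in one piece with retention of alkene geometry, and places it after the oxidative step. Geometry and configuration are settled in the small fragment 12, where they are easy to check. The forward reaction must couple the free ortho-bromophenol 7 without Z-to-E erosion. The C4' hydroxyl is left unprotected, which saves two steps.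

**12 to 11 to 8 and 9.** The C1''–B bond of 12 is traced to the terminal alkyne 11 by an anti-Markovnikov trans-hydroboration, which fixes the Z geometry. Alkyne 11 has the same ten carbons as (R)-citronellal 8: the aldehyde carbon becomes the alkyne terminus through the alkenyl sulfonate 10, formed with 9 and eliminated in the same flask. The stereocentre of 8 is beta to the carbonyl, is not enolised, and carries the configuration required at C3''.

**7 to 4 and 5.** This is the central disconnection: C3–C1' and O1–C2 are cut together. It divides the bromoisoflavone into the enaminone 4, which holds ring A and all carbons of ring C, and 2-bromophenol 5, which is ring B with its bromine already ortho to the hydroxyl. Neither partner needs a halide or metal at the coupling carbon. The forward step must join the alpha carbon of 4 to the para carbon of 5 by loss of two electrons and two protons, then let the ortho hydroxyl of ring A displace the amine at C2. The pivalate in 4 keeps ring A electron-poor and silent, and the chain is absent because it would not survive an anode.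

**4 to 2 and 3, and 2 to 1.** The enaminone C2–C3 bond comes from condensation of the methyl ketone 2 with the amide acetal 3, whose central carbon becomes C2 of ring C. Ketone 2 is the monoester of 2,4-dihydroxyacetophenone 1, acylated at the hydroxyl that is not hydrogen-bonded to the ketone. The precursor of the key step is thus two routine steps from a commodity chemical.

## Alternatives that were turned down

**Alternative 1:** Ring C is cut through C2=C3. In the forward direction diene A2, an aryl vinyl ether whose ketone carries a 1-arylvinyl group, would be closed by ring-closing metathesis with second-generation Grubbs catalyst in hot dilute toluene to the bis(methoxymethyl)-protected bromoisoflavone A1.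
- For: the conditions are neutral, the aryl bromide and acetals are safe, and both ring-forming atoms are fixed in A2, so there is no regiochemical question. On predictability of the ring-forming event it is stronger than the chosen route, whose key step must choose between several positions.
- Against: both alkenes are poor metathesis partners. The enol ether gives a heteroatom-stabilised ruthenium carbene that turns over slowly, and the other alkene is 1,1-disubstituted and conjugated to a ketone.
- Against: A2 needs about five steps, and its precursor with a free ortho hydroxyl would close by oxa-Michael addition instead. The ketone from which A2 is built already holds every ring atom except C2 and could be annulated with a one-carbon electrophile directly, so metathesis spends steps on a bond that condensation makes easily.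
- Against: the acetals of A1 come off only with acid, which must happen before the chain is attached, adding a step that converts A1 into the free diphenol A3.
- Comparison: the chosen route reaches 7 in three steps and forms C3–C1' and ring C together. It gives up certainty in the key step and offers convergence and step economy in return.

**Alternative 2:** The cut is at C3–C4 and O1–C2. The racemic trans-chalcone epoxide A4 would be opened at its benzylic carbon with BF3·OEt2, the aroyl group would shift to that carbon to give an alpha-formyl ketone, and methanolic HCl in the same flask would remove the acetals and let the ortho hydroxyl condense with the formyl group, giving 3'-bromo-7,4'-dihydroxyisoflavone A3.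
- For: the rearrangement belongs to a known reaction class, so on precedent this alternative is clearly stronger than the chosen key step.
- For: A3 is a free diphenol, one coupling from 14 with no deprotection afterwards, which is one step better than the chosen endgame.
- Against: A4 requires three acetal protections, an aldol condensation and an epoxidation, about five steps to A3.
- Against: the rearrangement has several competing channels. The bromine makes the benzylic cation slightly less stable, the Lewis acid also attacks the ortho acetal and frees a phenol that can open the epoxide itself, and a hydride shift instead of the aroyl shift leads to the isomeric 2-aryl skeleton.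
- Comparison: the chosen route offers a shorter, acetal-free approach that uses ring B as an unfunctionalised phenol, at the price of an unprecedented step that is backed by a fallback through known chemistry.

**Alternative 3:** The cut is at C4–C4a. The (Z)-3-aryloxy-2-arylacrylic acid A6 would be activated with P2O5 in CH3SO3H, and the acylium carbon would attack the ring position para to the methoxy group, giving the dimethyl ether A5.
- For: Friedel–Crafts acylation is robust and cheap, the bromide is tolerated, and the reaction type is known for chromones. In robustness of the ring-closing step it is stronger than the chosen route.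
- Against: only the Z acid can cyclise, and attack ortho to the methoxy group gives a 5-methoxy isomer as a minor pathway.
- Against: the methyl ethers of A5 need a reagent such as BBr3, which cannot be used after the chain is attached. A5 would have to be demethylated to A3 before coupling, adding a harsh step.
- Against: A6 itself needs several steps from a formylated arylacetate and a phenol.
- Comparison: the sequence is longer and fully linear. The chosen route carries a single protecting group that comes off by mild methanolysis at the end.

Key step: step 3

Assumption: (R)-citronellal 8 of high enantiomeric purity is used, because its stereocentre is carried unchanged to C3'' and no later step can raise the enantiomeric purity.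

## Route

Step 1
Reactants: 1 2,4-dihydroxyacetophenone
Product: 2 4-acetyl-3-hydroxyphenyl pivalate
Conditions: t-BuCOCl (1.05 equiv), Et3N (1.2 equiv), CH2Cl2, 0 °C to rt
Reagents that add atoms: pivaloyl chloride, CC(C)(C)C(=O)Cl
Why: Selective esterification of the more acidic, unhindered 4-hydroxyl; the 2-hydroxyl is held in a hydrogen bond to the ketone and flanked by the acetyl group, so one equivalent of the hindered acyl chloride should give the monoester.

Step 2
Reactants: 2 4-acetyl-3-hydroxyphenyl pivalate, 3 N,N-dimethylformamide dimethyl acetal
Product: 4 4-[(E)-3-(dimethylamino)prop-2-enoyl]-3-hydroxyphenyl pivalate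
Conditions: 3 (1.5 equiv), toluene, 80 °C
Reagents that add atoms: none
Why: Condensation of a methyl ketone with an amide acetal (enaminone formation) gives the E vinylogous amide; the chelated phenol is not alkylated and the hindered pivalate should withstand the methanol released.

Step 3
Reactants: 4 4-[(E)-3-(dimethylamino)prop-2-enoyl]-3-hydroxyphenyl pivalate, 5 2-bromophenol
Product: 7 3-(3-bromo-4-hydroxyphenyl)-4-oxo-4H-chromen-7-yl pivalate, via alpha-aryl enaminone 6 (not isolated)
Conditions: undivided cell, graphite anode, Pt cathode, constant current (about 5 mA cm−2, 2.2 F mol−1), 5 (4 equiv), Bu4NBF4 (0.1 M), (CF3)2CHOH, 20 °C; then 40 °C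
Reagents that add atoms: none
Why: Proposed new method: enaminone 4 should be oxidised at a lower potential than phenol 5, and loss of one electron at the anode gives a radical cation with radical character at C3 and iminium character at C2 that is attacked by the para carbon of 5, in the way enamine radical cations add to pi-nucleophiles. A second electron transfer and loss of two protons rearomatise ring B and restore the vinylogous amide, so that the C3–C1' bond of 6 results from a net two-electron dehydrogenative coupling while protons are reduced at the cathode. In the acidic, hydrogen-bond-donating solvent the ortho hydroxyl of ring A then adds to C2 of 6 in a 6-endo-trig conjugate addition and dimethylamine is expelled, which forms O1–C2 and closes ring C as an aromatic pyranone; no stereocentre is formed. The closest known reaction types are the anodic dehydrogenative phenol–arene cross-coupling in fluorinated alcohols and the electrophile-triggered alpha-functionalisation and annulation of ortho-hydroxyaryl enaminones to 3-substituted chromones. Cross-coupling over homo-coupling is needed and should follow from the gap in oxidation potential, the excess of 5 and the solvent, which solvates the phenol and suppresses its own oxidation. Para over ortho attack is needed and should follow from bromine blocking one ortho position and from the para carbon being the least hindered site with the largest orbital coefficient. Ring A stays out of the reaction because the pivalate and the acyl group make it electron-poor, and the charge is limited to little more than two faradays per mole so that the phenol of 7 is not oxidised further.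

Step 4
Reactants: 8 (R)-citronellal, 9 nonafluorobutane-1-sulfonyl fluoride
Product: 11 (R)-3,7-dimethyloct-6-en-1-yne, via alkenyl nonaflate 10 (not isolated)
Conditions: 9 (1.2 equiv), phosphazene base P2-Et, EtN=P(NMe2)2–N=P(NMe2)3 (2.3 equiv), DMF, −20 °C to rt
Reagents that add atoms: none
Why: One-pot conversion of an enolisable aldehyde into a terminal alkyne: the aldehyde enolate is O-sulfonylated by 9 to the alkenyl nonaflate 10 and a second equivalent of base effects beta-elimination of nonaflate; the stereocentre is beta to the carbonyl and is not deprotonated, and the base should be too weak to isomerise the alkyne to an allene.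

Step 5
Reactants: 11 (R)-3,7-dimethyloct-6-en-1-yne
Product: 12 2-[(1Z,3R)-3,7-dimethylocta-1,6-dien-1-yl]-4,4,5,5-tetramethyl-1,3,2-dioxaborolane
Conditions: 11 (1.2 equiv), pinacolborane (1.0 equiv), [Rh(cod)Cl]2 (1.5 mol%), P(i-Pr)3 (6 mol%), Et3N (1 equiv), cyclohexane, rt
Reagents that add atoms: pinacolborane, CC1(C)OBOC1(C)C
Why: Rhodium-catalysed anti-Markovnikov trans-hydroboration of a terminal alkyne: the alkyne rearranges to a rhodium vinylidene, boron migrates to the alpha carbon and reductive elimination places hydrogen and boron anti, giving the Z-alkenylboronate; the trisubstituted alkene and the propargylic stereocentre take no part.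

Step 6
Reactants: 7 3-(3-bromo-4-hydroxyphenyl)-4-oxo-4H-chromen-7-yl pivalate, 12 2-[(1Z,3R)-3,7-dimethylocta-1,6-dien-1-yl]-4,4,5,5-tetramethyl-1,3,2-dioxaborolane
Product: 13 3-{3-[(1Z,3R)-3,7-dimethylocta-1,6-dien-1-yl]-4-hydroxyphenyl}-4-oxo-4H-chromen-7-yl pivalate
Conditions: 12 (1.3 equiv), Pd(OAc)2 (5 mol%), SPhos (10 mol%), K3PO4 (3 equiv), THF/H2O (10:1), degassed, 60 °C
Reagents that add atoms: none
Why: Suzuki–Miyaura coupling of an aryl bromide with an alkenylboronate, which transfers the alkenyl group with retention of the Z geometry; the electron-rich biarylphosphine supports oxidative addition of zerovalent palladium into the bromophenoxide, and any pivalate lost to the aqueous base is harmless because step 7 removes it.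

Step 7
Reactants: 13 3-{3-[(1Z,3R)-3,7-dimethylocta-1,6-dien-1-yl]-4-hydroxyphenyl}-4-oxo-4H-chromen-7-yl pivalate
Product: 14 3-{3-[(1Z,3R)-3,7-dimethylocta-1,6-dien-1-yl]-4-hydroxyphenyl}-7-hydroxy-4H-chromen-4-one
Conditions: K2CO3 (1.5 equiv), MeOH, 0 °C to rt; aqueous NH4Cl work-up (pH about 6)
Reagents that add atoms: none
Why: Base-mediated methanolysis (transesterification) of the activated aryl pivalate; the 7-oxido chromone formed is deactivated towards attack at C2, the Z alkene and the stereocentre are inert to carbonate, and the buffered work-up avoids the acid that would cyclise the ortho-hydroxystyrene onto the C6''=C7'' alkene.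

## Compound list

1 | 2,4-dihydroxyacetophenone | CC(=O)c1ccc(O)cc1O | starting material
2 | 4-acetyl-3-hydroxyphenyl pivalate | CC(=O)c1ccc(OC(=O)C(C)(C)C)cc1O | intermediate
3 | N,N-dimethylformamide dimethyl acetal | COC(OC)N(C)C | starting material
4 | 4-[(E)-3-(dimethylamino)prop-2-enoyl]-3-hydroxyphenyl pivalate | CC(C)(C)C(=O)Oc1ccc(C(=O)/C=C/N(C)C)c(O)c1 | intermediate
5 | 2-bromophenol | Oc1ccccc1Br | starting material
6 | 4-[(E)-2-(3-bromo-4-hydroxyphenyl)-3-(dimethylamino)prop-2-enoyl]-3-hydroxyphenyl pivalate | CC(C)(C)C(=O)Oc1ccc(C(=O)/C(=C/N(C)C)c2ccc(O)c(Br)c2)c(O)c1 | intermediate (not isolated)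
7 | 3-(3-bromo-4-hydroxyphenyl)-4-oxo-4H-chromen-7-yl pivalate | CC(C)(C)C(=O)Oc1ccc2c(c1)occ(-c1ccc(O)c(Br)c1)c2=O | intermediate
8 | (R)-citronellal, (3R)-3,7-dimethyloct-6-enal | CC(C)=CCC[C@@H](C)CC=O | starting material
9 | nonafluorobutane-1-sulfonyl fluoride | O=S(=O)(F)C(F)(F)C(F)(F)C(F)(F)C(F)(F)F | starting material
10 | (3R)-3,7-dimethylocta-1,6-dien-1-yl nonafluorobutane-1-sulfonate (E/Z mixture at C1=C2, geometry not specified) | CC(C)=CCC[C@@H](C)C=COS(=O)(=O)C(F)(F)C(F)(F)C(F)(F)C(F)(F)F | intermediate (not isolated)
11 | (R)-3,7-dimethyloct-6-en-1-yne | CC(C)=CCC[C@@H](C)C#C | intermediate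
12 | 2-[(1Z,3R)-3,7-dimethylocta-1,6-dien-1-yl]-4,4,5,5-tetramethyl-1,3,2-dioxaborolane | CC(C)=CCC[C@@H](C)/C=C\B1OC(C)(C)C(C)(C)O1 | intermediate
13 | 3-{3-[(1Z,3R)-3,7-dimethylocta-1,6-dien-1-yl]-4-hydroxyphenyl}-4-oxo-4H-chromen-7-yl pivalate | CC(C)=CCC[C@@H](C)/C=C\c1cc(-c2coc3cc(OC(=O)C(C)(C)C)ccc3c2=O)ccc1O | intermediate
14 | 3-{3-[(1Z,3R)-3,7-dimethylocta-1,6-dien-1-yl]-4-hydroxyphenyl}-7-hydroxy-4H-chromen-4-one | CC(C)=CCC[C@@H](C)/C=C\c1cc(-c2coc3cc(O)ccc3c2=O)ccc1O | target

## Step count and least certain steps

Total step count: 7 (steps 1–3 for the bromoisoflavone, steps 4–5 for the boronate, steps 6–7 for the union and deprotection).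
Longest linear sequence: 5 steps (1, 2, 3, 6, 7).

**Step 3 (key step, proposed new method).**
- What may go wrong: premature acid-promoted ring closure of 4 in the fluorinated alcohol, with loss of the amine before any arylation, which removes the oxidisable and nucleophilic enaminone.
- What may go wrong: anodic homo-coupling or over-oxidation of the phenol, with film formation on the anode.
- What may go wrong: oxidation alpha to nitrogen leading to N-demethylation, or attack at the free ortho position of 5 instead of the para position.
- Fallback (known chemistry), from 4, returning at 7: iodine (I2) in CHCl3 at rt should effect electrophilic iodination at the enaminone alpha carbon and ring closure to 3-iodo-4-oxo-4H-chromen-7-yl pivalate F1. Suzuki–Miyaura coupling of F1 with (4-hydroxyphenyl)boronic acid (Pd(OAc)2, SPhos, KF, THF with a little water, 50 °C, chosen to spare the pivalate) should give 3-(4-hydroxyphenyl)-4-oxo-4H-chromen-7-yl pivalate F2. Monobromination ortho to the ring B hydroxyl with N-bromosuccinimide (1.0 equiv, MeCN, 0 °C) should then give 7, ring A being deactivated by its ester and carbonyl.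

**Step 4.**
- What may go wrong: slow elimination of the E-configured part of nonaflate 10, which requires a syn elimination.
- What may go wrong: aldol self-condensation of 8 before O-sulfonylation.
- What may go wrong: base-induced alkyne-to-allene isomerisation, which would erode the configuration at the propargylic carbon.
- Fallback, from 8, returning at 11, by removing one carbon and adding one back: proline-catalysed alpha-aminoxylation of 8 with nitrosobenzene, then NaBH4 in the same flask, should give (3R)-3,7-dimethyl-2-[(phenylamino)oxy]oct-6-en-1-ol F3. The configuration of the new C2 centre does not matter because that carbon is later excised. N–O cleavage (Zn, AcOH) should give (3R)-3,7-dimethyloct-6-ene-1,2-diol F4, and glycol cleavage with NaIO4 in THF/H2O should give (R)-2,6-dimethylhept-5-enal F5. Ohira–Bestmann homologation of F5 (dimethyl (1-diazo-2-oxopropyl)phosphonate, K2CO3, MeOH, 0 °C, kept cold to protect the alpha stereocentre) should give 11.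

**Step 5.**
- What may go wrong: incomplete trans-selectivity, with competing syn-hydroboration to the E boronate.
- What may go wrong: rhodium-hydride-mediated Z-to-E isomerisation of 12 on prolonged reaction.
- Fallback, from 11, returning at 12: deprotonation with n-BuLi (THF, −78 °C), trapping with 2-isopropoxy-4,4,5,5-tetramethyl-1,3,2-dioxaborolane and quenching with anhydrous HCl in ether should give 2-[(3R)-3,7-dimethyloct-6-en-1-yn-1-yl]-4,4,5,5-tetramethyl-1,3,2-dioxaborolane F6. Syn-hydrozirconation of F6 with Cp2Zr(H)Cl in THF, then protonolysis of the carbon–zirconium bond with water, should give 12 with the Z geometry fixed by the syn addition.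

**Step 6.**
- What may go wrong: slow oxidative addition into the electron-rich bromophenoxide, leaving time for protodeboronation of 12.
- What may go wrong: erosion of the Z geometry at palladium.
- Partial, uncontrolled loss of the pivalate may also occur but is harmless.
- Fallback, from 7 and 11, returning at 14: acylation of the C4' hydroxyl of 7 (t-BuCOCl, Et3N, 4-dimethylaminopyridine, CH2Cl2) should give 3-[3-bromo-4-(pivaloyloxy)phenyl]-4-oxo-4H-chromen-7-yl pivalate F7. The ester prevents cyclisation of an ortho-alkynylphenol to a benzofuran in the next step. Sonogashira coupling of F7 with 11 (Pd(PPh3)2Cl2, CuI, Et3N, 60 °C) should give 3-{3-[(3R)-3,7-dimethyloct-6-en-1-yn-1-yl]-4-(pivaloyloxy)phenyl}-4-oxo-4H-chromen-7-yl pivalate F8. Semi-hydrogenation of F8 (H2, Pd/CaCO3 poisoned with Pb(OAc)2, quinoline, EtOAc) should give the Z alkene 3-{3-[(1Z,3R)-3,7-dimethylocta-1,6-dien-1-yl]-4-(pivaloyloxy)phenyl}-4-oxo-4H-chromen-7-yl pivalate F9. Methanolysis of both esters of F9 (K2CO3, MeOH, buffered work-up) should give 14.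

## Further compounds

F1 | step 3 | 3-iodo-4-oxo-4H-chromen-7-yl pivalate | CC(C)(C)C(=O)Oc1ccc2c(c1)occ(I)c2=O
F2 | step 3 | 3-(4-hydroxyphenyl)-4-oxo-4H-chromen-7-yl pivalate | CC(C)(C)C(=O)Oc1ccc2c(c1)occ(-c1ccc(O)cc1)c2=O
F3 | step 4 | (3R)-3,7-dimethyl-2-[(phenylamino)oxy]oct-6-en-1-ol (C2 configuration not specified) | CC(C)=CCC[C@@H](C)C(CO)ONc1ccccc1
F4 | step 4 | (3R)-3,7-dimethyloct-6-ene-1,2-diol (C2 configuration not specified) | CC(C)=CCC[C@@H](C)C(O)CO
F5 | step 4 | (R)-2,6-dimethylhept-5-enal | CC(C)=CCC[C@@H](C)C=O
F6 | step 5 | 2-[(3R)-3,7-dimethyloct-6-en-1-yn-1-yl]-4,4,5,5-tetramethyl-1,3,2-dioxaborolane | CC(C)=CCC[C@@H](C)C#CB1OC(C)(C)C(C)(C)O1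
F7 | step 6 | 3-[3-bromo-4-(pivaloyloxy)phenyl]-4-oxo-4H-chromen-7-yl pivalate | CC(C)(C)C(=O)Oc1ccc2c(c1)occ(-c1ccc(OC(=O)C(C)(C)C)c(Br)c1)c2=O
F8 | step 6 | 3-{3-[(3R)-3,7-dimethyloct-6-en-1-yn-1-yl]-4-(pivaloyloxy)phenyl}-4-oxo-4H-chromen-7-yl pivalate | CC(C)=CCC[C@@H](C)C#Cc1cc(-c2coc3cc(OC(=O)C(C)(C)C)ccc3c2=O)ccc1OC(=O)C(C)(C)C
F9 | step 6 | 3-{3-[(1Z,3R)-3,7-dimethylocta-1,6-dien-1-yl]-4-(pivaloyloxy)phenyl}-4-oxo-4H-chromen-7-yl pivalate | CC(C)=CCC[C@@H](C)/C=C\c1cc(-c2coc3cc(OC(=O)C(C)(C)C)ccc3c2=O)ccc1OC(=O)C(C)(C)C
A1 | alternative 1 | 3-[3-bromo-4-(methoxymethoxy)phenyl]-7-(methoxymethoxy)-4H-chromen-4-one | COCOc1ccc2c(c1)occ(-c1ccc(OCOC)c(Br)c1)c2=O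
A2 | alternative 1 | 2-[3-bromo-4-(methoxymethoxy)phenyl]-1-[2-(ethenyloxy)-4-(methoxymethoxy)phenyl]prop-2-en-1-one | C=COc1cc(OCOC)ccc1C(=O)C(=C)c1ccc(OCOC)c(Br)c1
A3 | alternative 2 | 3-(3-bromo-4-hydroxyphenyl)-7-hydroxy-4H-chromen-4-one | Oc1ccc2c(c1)occ(-c1ccc(O)c(Br)c1)c2=O
A4 | alternative 2 | trans-[2,4-bis(methoxymethoxy)phenyl]{3-[3-bromo-4-(methoxymethoxy)phenyl]oxiran-2-yl}methanone (racemic, one enantiomer drawn) | O=C(c1ccc(OCOC)cc1OCOC)[C@H]1O[C@@H]1c1ccc(OCOC)c(Br)c1
A5 | alternative 3 | 3-(3-bromo-4-methoxyphenyl)-7-methoxy-4H-chromen-4-one | COc1ccc2c(c1)occ(-c1ccc(OC)c(Br)c1)c2=O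
A6 | alternative 3 | (Z)-2-(3-bromo-4-methoxyphenyl)-3-(3-methoxyphenoxy)prop-2-enoic acid | COc1cccc(O/C=C(\C(=O)O)c2ccc(OC)c(Br)c2)c1
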